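**Plan**

1. Cuts (daucane numbering: C1 = ring-fusion carbon with CH3, C2 = CH–OAc, C3 = CH2, C4 = C(OH)iPr, C5 = ring-fusion CH, C6 = CH–O-aroyl, C7=C8(CH3), C9 = C=O, C10 = CH2): both ester C–O bonds, then C6–C7, then C7–I/C8–CH3 and C9–C8 on the side arm, then C4–isopropyl, then C1–CH3 and C5–C6 on a cyclopentenone.
2. Enabling feature: in the seven-membered ring, C6–O, C7=C8 and C9=O form a γ-oxygenated enone with C7 held cis to C9. A C6 aldehyde on C5 and a (Z)-β-iodo enone on the C1 arm are therefore matched partners for a Ni/Cr-mediated (Nozaki–Hiyama–Kishi) closure of C6–C7.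
3. Forward order: the five-membered ring (ring A) is elaborated first from (R)-4-silyloxycyclopentenone; the C10–C7 arm is grown from an allyl group on C1; the seven-membered ring (ring B) closes in step 9; the two esters are set last.
4. Stereochemistry: only C2 is bought. Methyl cuprate addition anti to the C2 silyloxy group sets C1, and formaldehyde trapping of the same enolate sets C5. Isopropyl addition anti to the C5 side chain sets C4, and the ring closure sets C6 under control of C1 and C5.
5. The (Z) iodide and the C8 methyl arise together from alkoxide-directed anti-carbomagnesiation/iodination of a C9 propargylic alcohol; one oxidation then unveils both carbonyl partners.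

Key step: step 9

Remark: the daucane numbering above is used in all Why lines. Compounds 9 to 11 are carried as mixtures of epimers at the C9 carbinol carbon, which becomes the ketone in step 8. Compounds 1 and 15 and all reagents are taken as commercial.

**Step 1**
Reactants: 1 (R)-4-[(tert-butyldimethylsilyl)oxy]cyclopent-2-en-1-one
Product: 2 (3R,4R)-3-allyl-4-[(tert-butyldimethylsilyl)oxy]-1-[(trimethylsilyl)oxy]cyclopent-1-ene
Conditions: allylMgBr, CuBr·SMe2 (10 mol%), Me3SiCl, THF, −78 °C; Et3N/pentane work-up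
Reagents that add atoms: allylmagnesium bromide C=CC[Mg]Br; chlorotrimethylsilane C[Si](C)(C)Cl
Why: Copper-catalysed conjugate allylation accelerated by Me3SiCl should deliver the allyl group anti to the C2 silyloxy group and trap the enolate regiospecifically as its silyl enol ether; the new stereocenter is erased in step 2.

**Step 2**
Reactants: 2 silyl enol ether
Product: 3 (R)-3-allyl-4-[(tert-butyldimethylsilyl)oxy]cyclopent-2-en-1-one
Conditions: Pd(OAc)2 (1.1 equiv), MeCN, rt
Reagents that add atoms: none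
Why: Saegusa–Ito oxidation should return the enone, because the palladium enolate has only one β-hydrogen, on the allyl-bearing carbon, and the C2 stereocenter is not touched.

**Step 3**
Reactants: 3 allyl enone
Product: 5 (2R,3S,4R)-3-allyl-4-[(tert-butyldimethylsilyl)oxy]-2-(hydroxymethyl)-3-methylcyclopentan-1-one, via lithium enolate 4 (not isolated)
Conditions: Me2CuLi (2 equiv), Et2O, −78 to −20 °C; then CH2O (gas, from cracked paraformaldehyde), −78 °C; aq. NH4Cl
Reagents that add atoms: lithium dimethylcuprate [Li+].C[Cu-]C; formaldehyde C=O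
Why: Cuprate conjugate addition anti to the C2 silyloxy group should set the C1 quaternary center (methyl trans to the silyloxy group), and the regiodefined enolate should take up formaldehyde on the face of the small methyl group, away from the allyl and silyloxy groups, setting C5 (three-component enone coupling with enolate hydroxymethylation).

**Step 4**
Reactants: 5 hydroxymethyl ketone
Product: 6 (1S,2R,3S,4R)-3-allyl-4-[(tert-butyldimethylsilyl)oxy]-2-(hydroxymethyl)-3-methyl-1-(propan-2-yl)cyclopentan-1-ol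
Conditions: iPrMgCl (3.5 equiv), CeCl3 (3.5 equiv, dried), THF, −78 to −40 °C; aq. NH4Cl
Reagents that add atoms: isopropylmagnesium chloride CC(C)[Mg]Cl
Why: The weakly basic organocerium reagent should add 1,2 without enolisation, retro-aldol loss of formaldehyde or β-elimination of the silyloxy group, and should attack anti to the adjacent C5 side chain (held below the carbonyl as its cerium alkoxide chelate), so that the C4 hydroxyl ends up cis to CH2OH.

**Step 5**
Reactants: 6 allyl diol
Product: 8 2-[(1S,2R,3S,5R)-5-[(tert-butyldimethylsilyl)oxy]-3-hydroxy-2-(hydroxymethyl)-1-methyl-3-(propan-2-yl)cyclopentyl]acetaldehyde, via ozonide 7 (not isolated)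
Conditions: O3, CH2Cl2, −78 °C; then PPh3, −78 °C to rt
Reagents that add atoms: ozone [O-][O+]=O
Why: Ozonolysis with reductive work-up cleaves the only C=C bond, and the aldehyde should stay open because the C4 hydroxyl is trans to the arm and the cis C2 oxygen is silylated.

**Step 6**
Reactants: 8 aldehyde
Product: 9 1-[(1S,2R,3S,5R)-5-[(tert-butyldimethylsilyl)oxy]-3-hydroxy-2-(hydroxymethyl)-1-methyl-3-(propan-2-yl)cyclopentyl]but-3-yn-2-ol (both carbinol epimers)
Conditions: HC≡CMgBr (5 equiv), THF, −20 to 0 °C; aq. NH4Cl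
Reagents that add atoms: ethynylmagnesium bromide C#C[Mg]Br
Why: Grignard addition to the unhindered aldehyde tolerates the two free hydroxyls as alkoxides, and the new carbinol center is inconsequential because it becomes the C9 ketone.

**Step 7**
Reactants: 9 propargylic alcohol
Product: 11 (3Z)-1-[(1S,2R,3S,5R)-5-[(tert-butyldimethylsilyl)oxy]-3-hydroxy-2-(hydroxymethyl)-1-methyl-3-(propan-2-yl)cyclopentyl]-4-iodo-3-methylbut-3-en-2-ol (both carbinol epimers), via alkenylmagnesium species 10 (not isolated)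
Conditions: MeMgBr (8 equiv), CuI (20 mol%), THF/Et2O, −10 °C to rt; then I2, −78 to 0 °C; aq. Na2S2O3/NH4Cl
Reagents that add atoms: methylmagnesium bromide C[Mg]Br; iodine II
Why: Alkoxide-directed copper-catalysed anti-carbomagnesiation of the propargylic alkoxide should put the methyl group on C8 and magnesium on C7 inside a five-membered magnesium chelate, so that iodinolysis with retention gives only the (Z)-iodoalkene with iodine cis to C9.

**Step 8**
Reactants: 11 iodo triol
Product: 12 (1S,2S,3R,5S)-3-[(tert-butyldimethylsilyl)oxy]-5-hydroxy-2-[(3Z)-4-iodo-3-methyl-2-oxobut-3-en-1-yl]-2-methyl-5-(propan-2-yl)cyclopentane-1-carbaldehyde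
Conditions: Dess–Martin periodinane (3 equiv), NaHCO3, CH2Cl2, 0 °C to rt; used at once, protected from light
Reagents that add atoms: none
Why: Dess–Martin oxidation should convert the allylic secondary alcohol to the C9 enone and the primary alcohol to the C6 aldehyde in one buffered, non-epimerising operation, leaving the tertiary hydroxyl, the silyl ether and the vinyl iodide untouched.

**Step 9**
Reactants: 12 iodo enone aldehyde
Product: 14 (1S,2R,4S,5R,6R)-2-[(tert-butyldimethylsilyl)oxy]-4,6-dihydroxydauc-7-en-9-one (trans-fused hydroazulenone), via alkenylchromium species 13 (not isolated)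
Conditions: CrCl2 (10 equiv), NiCl2 (2 mol%), degassed DMSO, rt, slow addition of 12 to 0.003 M; aq. sodium serinate work-up
Reagents that add atoms: none
Why: Zerovalent nickel (from NiCl2 and CrCl2) inserts into the C7–I bond, transmetalation gives the C7 alkenyl trivalent chromium species 13 with retention of the (Z) geometry, and this adds to the C6 aldehyde to form the C6–C7 bond; the closest known reaction type is the intramolecular Nozaki–Hiyama–Kishi closure of β-iodo enones onto aldehydes. The seven-membered ring closes in the 7-exo-trig mode with respect to the aldehyde carbonyl, and the (Z) alkene already holds C7 cis to C9 as the ring requires. The new C6 stereocenter should be set by C1 and C5: in the chair-like transition state of the forming trans-fused cycloheptenone the bulky chromium-bound oxygen sits pseudo-equatorial, whereas the other face would force it into a 1,3-diaxial clash with the angular C1 methyl, so the C6 hydroxyl should emerge cis to H5 as in the target. The step needs chemoselectivity for the aldehyde over the C9 ketone, which is inherent to alkenylchromium reagents, and base-free conditions so that the β-hydroxy aldehyde neither epimerises at C5 nor undergoes retro-aldol cleavage or dehydration; high dilution favours cyclisation over oligomerisation.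

**Step 10**
Reactants: 14 bicyclic diol; 15 4-acetoxybenzoic acid
Product: 16 (1S,2R,4S,5R,6R)-6-[(4-acetoxybenzoyl)oxy]-2-[(tert-butyldimethylsilyl)oxy]-4-hydroxydauc-7-en-9-one
Conditions: 15 (1.5 equiv), DCC, DMAP (cat.), CH2Cl2, 0 °C to rt
Reagents that add atoms: 4-acetoxybenzoic acid CC(=O)Oc1ccc(cc1)C(O)=O
Why: Steglich esterification should acylate the only accessible hydroxyl, the secondary allylic C6 alcohol, with retention, the tertiary C4 hydroxyl being too hindered.

**Step 11**
Reactants: 16 silyl ether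
Product: 17 (1S,2R,4S,5R,6R)-6-[(4-acetoxybenzoyl)oxy]-2,4-dihydroxydauc-7-en-9-one
Conditions: HF·pyridine, pyridine, THF, 0 °C to rt
Reagents that add atoms: none
Why: Buffered fluoride desilylation should free the C2 hydroxyl without cleaving the aryl acetate or the allylic benzoate and without dehydrating the tertiary alcohol.

**Step 12**
Reactants: 17 C2 alcohol
Product: 18 (1S,2R,4S,5R,6R)-2-acetoxy-6-[(4-acetoxybenzoyl)oxy]-4-hydroxydauc-7-en-9-one
Conditions: Ac2O, pyridine, DMAP (cat.), CH2Cl2, 0 °C to rt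
Reagents that add atoms: acetic anhydride CC(=O)OC(C)=O
Why: DMAP-catalysed acetylation should esterify the secondary C2 hydroxyl, while the tertiary C4 hydroxyl flanked by the isopropyl group does not react.

**Step 13**
Reactants: 18 diacetate
Product: 19 (1S,2R,4S,5R,6R)-2-acetoxy-4-hydroxy-6-[(4-hydroxybenzoyl)oxy]dauc-7-en-9-one (target)
Conditions: NH4OAc (excess), MeOH/H2O 4:1, rt
Reagents that add atoms: none
Why: Chemoselective solvolysis of the aryl acetate should release only the phenol, since phenoxide is a far better leaving group than the alkoxides of the C2 acetate and the C6 benzoate.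

**Compound list**

1 | (R)-4-[(tert-butyldimethylsilyl)oxy]cyclopent-2-en-1-one | CC(C)(C)[Si](C)(C)O[C@@H]1CC(=O)C=C1 | starting material
2 | (3R,4R)-3-allyl-4-[(tert-butyldimethylsilyl)oxy]-1-[(trimethylsilyl)oxy]cyclopent-1-ene | CC(C)(C)[Si](C)(C)O[C@@H]1CC(O[Si](C)(C)C)=C[C@H]1CC=C | intermediate
3 | (R)-3-allyl-4-[(tert-butyldimethylsilyl)oxy]cyclopent-2-en-1-one | CC(C)(C)[Si](C)(C)O[C@@H]1CC(=O)C=C1CC=C | intermediate
4 | lithium enolate of (3S,4R)-3-allyl-4-[(tert-butyldimethylsilyl)oxy]-3-methylcyclopentanone | CC(C)(C)[Si](C)(C)O[C@@H]1CC(O[Li])=C[C@]1(C)CC=C | intermediate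
5 | (2R,3S,4R)-3-allyl-4-[(tert-butyldimethylsilyl)oxy]-2-(hydroxymethyl)-3-methylcyclopentan-1-one | CC(C)(C)[Si](C)(C)O[C@@H]1CC(=O)[C@@H](CO)[C@]1(C)CC=C | intermediate
6 | (1S,2R,3S,4R)-3-allyl-4-[(tert-butyldimethylsilyl)oxy]-2-(hydroxymethyl)-3-methyl-1-(propan-2-yl)cyclopentan-1-ol | CC(C)(C)[Si](C)(C)O[C@@H]1C[C@](O)(C(C)C)[C@@H](CO)[C@]1(C)CC=C | intermediate
7 | ozonide (1,2,4-trioxolane) of the allyl group of 6 | CC(C)(C)[Si](C)(C)O[C@@H]1C[C@](O)(C(C)C)[C@@H](CO)[C@]1(C)CC2OCOO2 | intermediate
8 | 2-[(1S,2R,3S,5R)-5-[(tert-butyldimethylsilyl)oxy]-3-hydroxy-2-(hydroxymethyl)-1-methyl-3-(propan-2-yl)cyclopentyl]acetaldehyde | CC(C)(C)[Si](C)(C)O[C@@H]1C[C@](O)(C(C)C)[C@@H](CO)[C@]1(C)CC=O | intermediate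
9 | 1-[(1S,2R,3S,5R)-5-[(tert-butyldimethylsilyl)oxy]-3-hydroxy-2-(hydroxymethyl)-1-methyl-3-(propan-2-yl)cyclopentyl]but-3-yn-2-ol, both carbinol epimers | CC(C)(C)[Si](C)(C)O[C@@H]1C[C@](O)(C(C)C)[C@@H](CO)[C@]1(C)CC(O)C#C | intermediate
10 | (Z)-alkenylmagnesium bromide of 9 after methyl addition, all three hydroxyls as bromomagnesium alkoxides | CC(C)(C)[Si](C)(C)O[C@@H]1C[C@](O[Mg]Br)(C(C)C)[C@@H](CO[Mg]Br)[C@]1(C)CC(O[Mg]Br)/C(C)=C\[Mg]Br | intermediate
11 | (3Z)-1-[(1S,2R,3S,5R)-5-[(tert-butyldimethylsilyl)oxy]-3-hydroxy-2-(hydroxymethyl)-1-methyl-3-(propan-2-yl)cyclopentyl]-4-iodo-3-methylbut-3-en-2-ol, both carbinol epimers | CC(C)(C)[Si](C)(C)O[C@@H]1C[C@](O)(C(C)C)[C@@H](CO)[C@]1(C)CC(O)/C(C)=C\I | intermediate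
12 | (1S,2S,3R,5S)-3-[(tert-butyldimethylsilyl)oxy]-5-hydroxy-2-[(3Z)-4-iodo-3-methyl-2-oxobut-3-en-1-yl]-2-methyl-5-(propan-2-yl)cyclopentane-1-carbaldehyde | CC(C)(C)[Si](C)(C)O[C@@H]1C[C@](O)(C(C)C)[C@@H](C=O)[C@]1(C)CC(=O)/C(C)=C\I | intermediate
13 | (Z)-alkenylchromium dichloride formed from 12 at C7 | CC(C)(C)[Si](C)(C)O[C@@H]1C[C@](O)(C(C)C)[C@@H](C=O)[C@]1(C)CC(=O)/C(C)=C\[Cr](Cl)Cl | intermediate
14 | (1S,2R,4S,5R,6R)-2-[(tert-butyldimethylsilyl)oxy]-4,6-dihydroxydauc-7-en-9-one | CC(C)(C)[Si](C)(C)O[C@@H]1C[C@](O)(C(C)C)[C@H]2[C@H](O)C=C(C)C(=O)C[C@]12C | intermediate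
15 | 4-acetoxybenzoic acid | CC(=O)Oc1ccc(cc1)C(O)=O | starting material
16 | (1S,2R,4S,5R,6R)-6-[(4-acetoxybenzoyl)oxy]-2-[(tert-butyldimethylsilyl)oxy]-4-hydroxydauc-7-en-9-one | CC(C)(C)[Si](C)(C)O[C@@H]1C[C@](O)(C(C)C)[C@H]2[C@H](OC(=O)c3ccc(OC(C)=O)cc3)C=C(C)C(=O)C[C@]12C | intermediate
17 | (1S,2R,4S,5R,6R)-6-[(4-acetoxybenzoyl)oxy]-2,4-dihydroxydauc-7-en-9-one | O[C@@H]1C[C@](O)(C(C)C)[C@H]2[C@H](OC(=O)c3ccc(OC(C)=O)cc3)C=C(C)C(=O)C[C@]12C | intermediate
18 | (1S,2R,4S,5R,6R)-2-acetoxy-6-[(4-acetoxybenzoyl)oxy]-4-hydroxydauc-7-en-9-one | CC(=O)O[C@@H]1C[C@](O)(C(C)C)[C@H]2[C@H](OC(=O)c3ccc(OC(C)=O)cc3)C=C(C)C(=O)C[C@]12C | intermediate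
19 | (1S,2R,4S,5R,6R)-2-acetoxy-4-hydroxy-6-[(4-hydroxybenzoyl)oxy]dauc-7-en-9-one | CC(=O)O[C@@H]1C[C@](O)(C(C)C)[C@H]2[C@H](OC(=O)c3ccc(O)cc3)C=C(C)C(=O)C[C@]12C | target

**Count and risks**

Total step count: 13. Longest linear sequence: 13 steps (1 to 19); compound 15 is bought.

Steps most likely to fail:

Step 9. The alkenylchromium may add to the other face of the aldehyde, for example if chelation to the C4 alkoxide forces the chromium-bound oxygen axial, so that the C6 epimer predominates. The fallback sets out from 12: the same closure would then give the 6-epi alcohol F1. This would be esterified with inversion under Mitsunobu conditions (15, PPh3, diisopropyl azodicarboxylate, toluene, 0 °C), the acid attacking C6 from the face opposite the activated oxygen. The route is rejoined at 16.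

Step 7. Carbomagnesiation of the poorly soluble tris-alkoxide may stall, or the alkenylmagnesium may be protonated before iodine is added, so that the methyl group or the iodide is not installed cleanly. The fallback sets out from 9 and defers the C8 methyl. Dess–Martin oxidation of 9 would give the ynone aldehyde F2. Hydroiodination (NaI, AcOH, rt) would give the (Z)-β-iodo enone aldehyde F3 by anti addition. The same CrCl2/NiCl2 closure would give the 8-desmethyl bicyclic alcohol F4. α-Iodination of the enone (I2, pyridine, CH2Cl2) would give the 8-iodo enone F5. Stille methylation (Me4Sn, Pd2(dba)3, AsPh3, CuI, N-methylpyrrolidone, 60 °C) would then return the route to 14.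

Step 4. The isopropyl nucleophile may attack from the face anti to the C2 silyloxy group instead of anti to the C5 side chain, giving the C4 epimer. The fallback sets out from 5 and delivers oxygen, not carbon, under hydroxyl direction. Silylation (Et3SiCl, imidazole) would give the triethylsilyl ether F6. Kinetic enolisation towards C3 with in situ trapping (KN(SiMe3)2, PhNTf2, THF, −78 °C) would give the enol triflate F7. Cross-coupling (iPrMgCl, Fe(acac)3 cat., THF/N-methylpyrrolidone, −20 °C) would give the isopropyl cyclopentene F8. Mild acid (pyridinium p-toluenesulfonate, MeOH) would free the homoallylic alcohol F9. Epoxidation with VO(acac)2 and t-BuOOH should be directed by the CH2OH group to its own face and give the epoxide F10. LiAlH4 should open it at the secondary carbon C3 and return the route to 6.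

Further compounds
F1 | step 9 | (1S,2R,4S,5R,6S)-2-[(tert-butyldimethylsilyl)oxy]-4,6-dihydroxydauc-7-en-9-one (C6 epimer of 14) | CC(C)(C)[Si](C)(C)O[C@@H]1C[C@](O)(C(C)C)[C@H]2[C@@H](O)C=C(C)C(=O)C[C@]12C
F2 | step 7 | (1S,2S,3R,5S)-3-[(tert-butyldimethylsilyl)oxy]-5-hydroxy-2-methyl-2-(2-oxobut-3-yn-1-yl)-5-(propan-2-yl)cyclopentane-1-carbaldehyde | CC(C)(C)[Si](C)(C)O[C@@H]1C[C@](O)(C(C)C)[C@@H](C=O)[C@]1(C)CC(=O)C#C
F3 | step 7 | (1S,2S,3R,5S)-3-[(tert-butyldimethylsilyl)oxy]-5-hydroxy-2-[(3Z)-4-iodo-2-oxobut-3-en-1-yl]-2-methyl-5-(propan-2-yl)cyclopentane-1-carbaldehyde | CC(C)(C)[Si](C)(C)O[C@@H]1C[C@](O)(C(C)C)[C@@H](C=O)[C@]1(C)CC(=O)/C=C\I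
F4 | step 7 | 8-desmethyl analogue of 14 (C7=C8 disubstituted enone) | CC(C)(C)[Si](C)(C)O[C@@H]1C[C@](O)(C(C)C)[C@H]2[C@H](O)C=CC(=O)C[C@]12C
F5 | step 7 | 8-iodo-8-desmethyl analogue of 14 (α-iodo enone) | CC(C)(C)[Si](C)(C)O[C@@H]1C[C@](O)(C(C)C)[C@H]2[C@H](O)C=C(I)C(=O)C[C@]12C
F6 | step 4 | triethylsilyl ether of 5 at the primary hydroxyl | CC(C)(C)[Si](C)(C)O[C@@H]1CC(=O)[C@@H](CO[Si](CC)(CC)CC)[C@]1(C)CC=C
F7 | step 4 | enol triflate of F6 (double bond C3=C4) | CC(C)(C)[Si](C)(C)O[C@@H]1C=C(OS(=O)(=O)C(F)(F)F)[C@@H](CO[Si](CC)(CC)CC)[C@]1(C)CC=C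
F8 | step 4 | 4-isopropyl cyclopentene from F7 (double bond C3=C4, triethylsilyl ether) | CC(C)(C)[Si](C)(C)O[C@@H]1C=C(C(C)C)[C@@H](CO[Si](CC)(CC)CC)[C@]1(C)CC=C
F9 | step 4 | homoallylic alcohol from F8 (free CH2OH) | CC(C)(C)[Si](C)(C)O[C@@H]1C=C(C(C)C)[C@@H](CO)[C@]1(C)CC=C
F10 | step 4 | C3–C4 epoxide of F9, oxygen cis to CH2OH | CC(C)(C)[Si](C)(C)O[C@@H]1[C@H]2O[C@@]2(C(C)C)[C@@H](CO)[C@]1(C)CC=C
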